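**Strategy.** Ring A (C1, C10–C14; briarane numbering) carries oxygen on C14 and C11 in a 1,4-relationship and a methyl group on C11. This pattern is read as a 2-silyloxydiene (C13=C14–C1=C10) plus methacrolein (C12=C11). One catalytic enantioselective Diels–Alder reaction joins C12–C13 and C10–C11, sets C10 and C11, and leaves a regiodefined C14 enol silane. The formyl group is later exchanged for the C11 hydroxyl by Baeyer–Villiger oxidation. The stored enolate then builds quaternary C1 and C2 by a samarium aldol, Evans–Tishchenko reduction sets C14, a Nozaki–Hiyama–Kishi reaction closes ring B at C6–C7, and a samarium Reformatsky reaction forms the lactone.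

Key step: step 3

Remark (numbering): briarane numbering is used for all intermediates: ring A = C1, C10, C11, C12, C13, C14 (CH3-15 on C1, CH3-20 on C11); ring B = C1 to C10 (CH3-16 on C5); lactone = C7–O–C19(=O)–C17(CH3-18)–C8.

Remark (assumption): the (S)-configured oxazaborolidinium catalyst of step 3 is assumed, from its accepted pre-transition-state model, to direct the diene to the Re face of the alpha carbon of methacrolein; if the sense were the opposite, the (R)-catalyst would be used.

**Step 1**
Reactants: 1 (tert-butyldimethylsilyloxy)acetaldehyde; 2 3-(triphenylphosphoranylidene)butan-2-one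
Product: 3 (E)-5-[(tert-butyldimethylsilyl)oxy]-3-methylpent-3-en-2-one
Conditions: toluene, 90 °C
Reagents that add atoms: none
Why: Wittig olefination with a stabilised, alpha-branched ylide should give the (E)-enone (acetyl trans to CH2OTBS), which already holds C13, C14, C1, C15, C10 and C9.

**Step 2**
Reactants: 3 (E)-enone
Product: 4 (E)-1-[(tert-butyldimethylsilyl)oxy]-3-methyl-4-[(triisopropylsilyl)oxy]penta-2,4-diene
Conditions: TIPSOTf, Et3N, CH2Cl2, 0 °C
Reagents that add atoms: triisopropylsilyl triflate, CC(C)[Si](OS(=O)(=O)C(F)(F)F)(C(C)C)C(C)C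
Why: soft enolisation and O-silylation of the methyl ketone (deprotonation at the alpha' methyl group) should give the cross-conjugated 2-silyloxy-1,3-diene without touching the C1=C10 geometry.

**Step 3**
Reactants: 4 (E)-2-silyloxydiene; 5 methacrolein
Product: 6 (1S,2R)-2-{[(tert-butyldimethylsilyl)oxy]methyl}-1,3-dimethyl-4-[(triisopropylsilyl)oxy]cyclohex-3-ene-1-carbaldehyde (ring A; C11 formyl cis to the C10 CH2OTBS group)
Conditions: (S)-3,3-diphenyl-1-(2-methylphenyl)tetrahydro-1H,3H-pyrrolo[1,2-c][1,3,2]oxazaborole (20 mol%), Tf2NH (18 mol%), 5 (3 equiv), CH2Cl2, −78 → −40 °C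
Reagents that add atoms: none
Why: The triflimide-activated oxazaborolidine binds methacrolein (s-trans, formyl C–H···O contact) and lowers its LUMO, so that a concerted, asynchronous (4+2) cycloaddition with the electron-rich diene forms C12–C13 (leading bond) and C10–C11; the closest known reaction type is the oxazaborolidinium-catalysed Diels–Alder reaction of 2-substituted acroleins with 2-silyloxy-1,3-dienes. Ring A (C1, C10–C14) is closed by this intermolecular suprafacial cycloaddition of a four-carbon and a two-carbon unit. C11 is set by the catalyst, which shields one face of the enal so that the diene adds to the Re face of the alpha carbon, and C10 is set relative to C11 by the E geometry of C1=C10 together with the endo orientation of the formyl group (CH2OTBS cis to CHO, as is usual for acyclic E-dienes with methacrolein). The step needs regioselectivity, which the C14 silyloxy group and the C10 alkyl group secure together by placing the largest HOMO coefficient on C13, and it needs endo selectivity, which the exo position of the small alpha-methyl group favours. The C14/C1 enol silane survives as a regiodefined enolate equivalent.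

**Step 4**
Reactants: 6 Diels–Alder adduct
Product: 7 3-bromo-2-{[(tert-butyldimethylsilyl)oxy]methyl}-1,3-dimethyl-4-oxocyclohexane-1-carbaldehyde with C10 and C11 as in 6 (both C1 bromide epimers)
Conditions: NBS, NaHCO3, THF, −78 → 0 °C
Reagents that add atoms: N-bromosuccinimide, O=C1CCC(=O)N1Br
Why: electrophilic bromination of the silyl enol ether occurs only at C1 and stores the regiodefined enolate as a tertiary alpha-bromo ketone that is inert to peracid; the C1 configuration is irrelevant because both epimers converge in step 11.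

**Step 5**
Reactants: 7 alpha-bromo ketone aldehyde
Product: 9 2-bromo-3-{[(tert-butyldimethylsilyl)oxy]methyl}-4-hydroxy-2,4-dimethylcyclohexan-1-one (C11 hydroxyl cis to CH2OTBS), via tertiary formate 8 (not isolated)
Conditions: mCPBA, NaHCO3, CH2Cl2, 0 °C → rt; then KHCO3, MeOH/H2O, 0 °C
Reagents that add atoms: meta-chloroperoxybenzoic acid, OOC(=O)c1cccc(Cl)c1
Why: Baeyer–Villiger oxidation of the alpha-quaternary aldehyde (the tertiary alkyl group migrates with retention at C11) and mild methanolysis of the formate should give the C11 carbinol cis to C9, the weak base being chosen to avoid Favorskii chemistry of the bromo ketone.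

**Step 6**
Reactants: 9 tertiary alcohol
Product: 10 2-bromo-4-[(tert-butyldimethylsilyl)oxy]-3-{[(tert-butyldimethylsilyl)oxy]methyl}-2,4-dimethylcyclohexan-1-one
Conditions: TBSOTf, 2,6-lutidine, CH2Cl2, 0 °C → rt
Reagents that add atoms: tert-butyldimethylsilyl triflate, CC(C)(C)[Si](C)(C)OS(=O)(=O)C(F)(F)F
Why: silylation of the hindered tertiary alcohol with the silyl triflate removes the only acidic proton that could quench the samarium enolate of step 11.

**Step 7**
Reactants: 11 propargyl alcohol
Product: 13 (Z)-3-iodo-2-methylprop-2-en-1-ol, via alkenylmagnesium alkoxide 12 (not isolated)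
Conditions: MeMgBr (3 equiv), CuI (10 mol%), THF, −10 °C → rt; then I2, −78 → 0 °C
Reagents that add atoms: methylmagnesium bromide, C[Mg]Br; iodine, II
Why: copper-catalysed anti-carbomagnesiation of the propargylic alkoxide through the five-membered magnesium chelate, then iodinolysis with retention, fixes the Z geometry (iodine cis to CH2OH) that later becomes the C5=C6 geometry.

**Step 8**
Reactants: 13 (Z)-iodo allylic alcohol
Product: 14 (Z)-3-bromo-1-iodo-2-methylprop-1-ene
Conditions: CBr4, PPh3, CH2Cl2, 0 °C
Reagents that add atoms: carbon tetrabromide, BrC(Br)(Br)Br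
Why: Appel bromination of the primary allylic alcohol proceeds without allylic transposition or loss of the alkene geometry.

**Step 9**
Reactants: 14 allylic bromide
Product: 15 tert-butyl (Z)-5-iodo-4-methylpent-4-enoate
Conditions: LiN(iPr)2, tert-butyl acetate, THF, −78 °C; then 14, −78 → −30 °C
Reagents that add atoms: tert-butyl acetate (as its lithium enolate), CC(=O)OC(C)(C)C
Why: SN2 alkylation of the lithium ester enolate with the reactive allylic bromide adds C2 and C3, the vinyl iodide being inert to the enolate.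

**Step 10**
Reactants: 15 tert-butyl ester
Product: 16 (Z)-5-iodo-4-methylpent-4-enal
Conditions: iBu2AlH, CH2Cl2, −78 °C; Rochelle salt work-up
Reagents that add atoms: none
Why: partial reduction of the ester at low temperature stops at the aluminium hemiacetal, which gives the aldehyde on work-up.

**Step 11**
Reactants: 10 alpha-bromo ketone; 16 (Z)-5-iodo-4-methylpent-4-enal
Product: 17 aldol adduct (C14 ketone; quaternary C1 with CH3-15 and the (2S)-hydroxy side chain C2–C6; C1, C2, C10, C11 as in the target)
Conditions: SmI2 (2.2 equiv, added slowly to 10 + 16), THF, −78 °C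
Reagents that add atoms: none
Why: samarium Barbier-type (Reformatsky-type) aldol, in which reduction of the C–Br bond gives the trivalent samarium enolate regiospecifically at C1 and this adds to 16 through a chelated chair transition state on the face anti to the C10 side chain and the C11 silyloxy group, setting quaternary C1 (side chain alpha) and C2 (hydroxyl syn to CH3-15, anti to the C1–C10 bond).

**Step 12**
Reactants: 17 aldol adduct
Product: 18 C2 acetate C14 alcohol (1,3-anti; C14 hydroxyl alpha)
Conditions: acetaldehyde (10 equiv), SmI2 (0.3 equiv), THF, −10 °C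
Reagents that add atoms: acetaldehyde, CC=O
Why: Evans–Tishchenko reduction, in which the samarium-bound hemiacetal formed from the C2 hydroxyl and acetaldehyde delivers hydride intramolecularly to C14, sets the 1,3-anti C14 carbinol and leaves the C2 oxygen as its acetate in the same operation.

**Step 13**
Reactants: 18 C2 acetate C14 alcohol
Product: 19 C14 tert-butyldimethylsilyl ether of 18
Conditions: TBSOTf, 2,6-lutidine, CH2Cl2, 0 °C → rt
Reagents that add atoms: tert-butyldimethylsilyl triflate, CC(C)(C)[Si](C)(C)OS(=O)(=O)C(F)(F)F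
Why: silylation of the hindered axial C14 hydroxyl protects it from the later oxidations and acylations without acyl migration.

**Step 14**
Reactants: 19 tris-silyl ether
Product: 20 primary C9 alcohol (C11 and C14 silyl ethers kept)
Conditions: HF·pyridine, pyridine, THF, 0 °C
Reagents that add atoms: none
Why: buffered fluoride cleaves the unhindered primary silyl ether much faster than the tertiary and the hindered secondary ones.

**Step 15**
Reactants: 20 primary alcohol
Product: 21 C9 aldehyde
Conditions: Dess–Martin periodinane, NaHCO3, CH2Cl2, 0 °C → rt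
Reagents that add atoms: none
Why: neutral Dess–Martin oxidation gives the aldehyde, whose C10 centre is the thermodynamically preferred equatorial epimer and so is not at risk.

**Step 16**
Reactants: 21 C9 aldehyde
Product: 22 homoallylic alcohol (C9 hydroxyl as in the target; C8 4-methoxybenzyl ether syn to it; C7 terminal vinyl group)
Conditions: allyl 4-methoxybenzyl ether, sec-BuLi, THF, −78 °C; (+)-Ipc2BOMe [from (−)-alpha-pinene]; BF3·OEt2; then 21, −78 °C → rt; ethanolamine work-up
Reagents that add atoms: (Z)-[3-(4-methoxybenzyloxy)allyl]diisopinocampheylborane (made in the flask from allyl 4-methoxybenzyl ether, C=CCOCc1ccc(OC)cc1), COc1ccc(CO/C=C\CB(C2CC3CC(C2C)C3(C)C)C2CC3CC(C2C)C3(C)C)cc1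
Why: Brown alkoxyallylboration, in which the (Z)-gamma-alkoxyallylborane adds through a closed chair transition state to the Re face of the aldehyde under control of the isopinocampheyl groups, sets C9 as in the target and C8 syn to it, C8 being kept only as a temporary control element for C7.

**Step 17**
Reactants: 22 homoallylic alcohol
Product: 23 C9 acetate
Conditions: Ac2O, DMAP, pyridine, CH2Cl2, rt
Reagents that add atoms: acetic anhydride, CC(=O)OC(C)=O
Why: DMAP-catalysed acetylation of the only free hydroxyl installs the second acetate of the target.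

**Step 18**
Reactants: 23 C9 acetate with terminal vinyl group
Product: 25 C7 aldehyde (C8 ether and C9 acetate unchanged), via vicinal diol 24 (not isolated)
Conditions: OsO4 (2 mol%), NaIO4, 2,6-lutidine, dioxane/H2O, rt
Reagents that add atoms: osmium tetroxide, O=[Os](=O)(=O)=O; water, O
Why: Lemieux–Johnson cleavage, in which OsO4 should dihydroxylate the monosubstituted vinyl group much faster than the electron-poor, trisubstituted iodoalkene before periodate cleaves the diol.

**Step 19**
Reactants: 25 C7 aldehyde with (Z)-vinyl iodide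
Product: 26 ten-membered carbocycle (ring B closed; C7 hydroxyl as in the target; C8 4-methoxybenzyl ether)
Conditions: CrCl2 (10 equiv), NiCl2 (0.1 equiv), DMSO/THF, rt, 0.003 M, slow addition of 25
Reagents that add atoms: none
Why: Nozaki–Hiyama–Kishi reaction, in which zerovalent nickel inserts into the C–I bond and transmetalation gives an alkenylchromium that adds only to the aldehyde, closes ring B at C6–C7 with retention of the Z geometry, and C7 should form by Felkin–Anh addition anti to the C8 ether (a C7 epimer could still be used through Mitsunobu esterification with inversion in step 20).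

**Step 20**
Reactants: 26 macrocyclic allylic alcohol
Product: 27 C7 2-bromopropionate (both CHBr epimers)
Conditions: 2-bromopropionyl bromide, pyridine, CH2Cl2, −20 → 0 °C
Reagents that add atoms: 2-bromopropionyl bromide, CC(Br)C(Br)=O
Why: acylation of the C7 hydroxyl attaches C17, C18 and C19 as a latent ester enolate.

**Step 21**
Reactants: 27 C7 2-bromopropionate
Product: 28 C8 alcohol
Conditions: DDQ, CH2Cl2/pH 7 buffer, 0 °C
Reagents that add atoms: none
Why: oxidative cleavage of the 4-methoxybenzyl ether under buffered conditions frees the C8 hydroxyl without acyl migration (used crude).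

**Step 22**
Reactants: 28 C8 alcohol
Product: 29 C8 ketone (alpha-acyloxy ketone)
Conditions: Dess–Martin periodinane, NaHCO3, CH2Cl2, 0 °C
Reagents that add atoms: none
Why: buffered Dess–Martin oxidation removes the temporary C8 stereocentre and gives the ketone without epimerising C7 or C9.

**Step 23**
Reactants: 29 C8 ketone
Product: 30 11,14-bis(tert-butyldimethylsilyl) ether of the target (lactone closed; C8 and C17 as in the target)
Conditions: SmI2 (2.2 equiv), THF, −78 °C; aqueous NH4Cl at −78 °C
Reagents that add atoms: none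
Why: samarium-mediated intramolecular Reformatsky reaction, in which reduction of the alpha-bromo ester gives a samarium enolate held on the C7 oxygen that adds 5-exo to the C8 ketone on the face that keeps C6 and C9 trans and turns CH3-18 away from C9 (cis to the chelated C8 oxygen), sets C8 and C17.

**Step 24**
Reactants: 30 bis-silyl ether
Product: 31 target
Conditions: HF (48% aq), MeCN, 0 °C → rt
Reagents that add atoms: none
Why: acidic fluoride removes the tertiary C11 and secondary C14 silyl ethers while acetates and lactone remain, so that no acyl migration should occur.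

**Compound list**

1 | (tert-butyldimethylsilyloxy)acetaldehyde | O=CCO[Si](C)(C)C(C)(C)C | starting material
2 | 3-(triphenylphosphoranylidene)butan-2-one | CC(=O)C(C)=P(c1ccccc1)(c1ccccc1)c1ccccc1 | starting material
3 | (E)-5-[(tert-butyldimethylsilyl)oxy]-3-methylpent-3-en-2-one | CC(=O)/C(C)=C/CO[Si](C)(C)C(C)(C)C | intermediate
4 | (E)-1-[(tert-butyldimethylsilyl)oxy]-3-methyl-4-[(triisopropylsilyl)oxy]penta-2,4-diene | C=C(O[Si](C(C)C)(C(C)C)C(C)C)/C(C)=C/CO[Si](C)(C)C(C)(C)C | intermediate
5 | methacrolein | C=C(C)C=O | starting material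
6 | (1S,2R)-2-{[(tert-butyldimethylsilyl)oxy]methyl}-1,3-dimethyl-4-[(triisopropylsilyl)oxy]cyclohex-3-ene-1-carbaldehyde | CC(C)(C)[Si](C)(C)OC[C@@H]1C(C)=C(O[Si](C(C)C)(C(C)C)C(C)C)CC[C@]1(C)C=O | intermediate
7 | 3-bromo-2-{[(tert-butyldimethylsilyl)oxy]methyl}-1,3-dimethyl-4-oxocyclohexane-1-carbaldehyde, C10 and C11 as in 6, both C1 epimers | CC(C)(C)[Si](C)(C)OC[C@@H]1C(C)(Br)C(=O)CC[C@]1(C)C=O | intermediate
8 | formate ester of 9 (C11 O-formyl) | CC(C)(C)[Si](C)(C)OC[C@@H]1C(C)(Br)C(=O)CC[C@]1(C)OC=O | intermediate (not isolated)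
9 | 2-bromo-3-{[(tert-butyldimethylsilyl)oxy]methyl}-4-hydroxy-2,4-dimethylcyclohexan-1-one, C10 and C11 as in the target | CC(C)(C)[Si](C)(C)OC[C@@H]1C(C)(Br)C(=O)CC[C@]1(C)O | intermediate
10 | 2-bromo-4-[(tert-butyldimethylsilyl)oxy]-3-{[(tert-butyldimethylsilyl)oxy]methyl}-2,4-dimethylcyclohexan-1-one | CC(C)(C)[Si](C)(C)OC[C@@H]1C(C)(Br)C(=O)CC[C@]1(C)O[Si](C)(C)C(C)(C)C | intermediate
11 | propargyl alcohol | C#CCO | starting material
12 | bromomagnesium (Z)-3-(bromomagnesio)-2-methylprop-2-en-1-olate | Br[Mg]OC/C(C)=C\[Mg]Br | intermediate (not isolated)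
13 | (Z)-3-iodo-2-methylprop-2-en-1-ol | OC/C(C)=C\I | intermediate
14 | (Z)-3-bromo-1-iodo-2-methylprop-1-ene | BrC/C(C)=C\I | intermediate
15 | tert-butyl (Z)-5-iodo-4-methylpent-4-enoate | CC(C)(C)OC(=O)CC/C(C)=C\I | intermediate
16 | (Z)-5-iodo-4-methylpent-4-enal | O=CCC/C(C)=C\I | intermediate
17 | aldol adduct: 4-[(tert-butyldimethylsilyl)oxy]-3-{[(tert-butyldimethylsilyl)oxy]methyl}-2-[(1S,4Z)-1-hydroxy-5-iodo-4-methylpent-4-en-1-yl]-2,4-dimethylcyclohexan-1-one, ring centres as C1, C10, C11 of the target | CC(C)(C)[Si](C)(C)OC[C@@H]1[C@@](C)([C@@H](O)CC/C(C)=C\I)C(=O)CC[C@]1(C)O[Si](C)(C)C(C)(C)C | intermediate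
18 | C2 acetate, C14 alcohol (14-hydroxyl alpha, anti to the C2 oxygen) | CC(C)(C)[Si](C)(C)OC[C@@H]1[C@@](C)([C@@H](OC(C)=O)CC/C(C)=C\I)[C@@H](O)CC[C@]1(C)O[Si](C)(C)C(C)(C)C | intermediate
19 | C2 acetate with C9, C11 and C14 tert-butyldimethylsilyl ethers | CC(C)(C)[Si](C)(C)OC[C@@H]1[C@@](C)([C@@H](OC(C)=O)CC/C(C)=C\I)[C@@H](O[Si](C)(C)C(C)(C)C)CC[C@]1(C)O[Si](C)(C)C(C)(C)C | intermediate
20 | primary C9 alcohol | OC[C@@H]1[C@@](C)([C@@H](OC(C)=O)CC/C(C)=C\I)[C@@H](O[Si](C)(C)C(C)(C)C)CC[C@]1(C)O[Si](C)(C)C(C)(C)C | intermediate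
21 | C9 aldehyde | O=C[C@@H]1[C@@](C)([C@@H](OC(C)=O)CC/C(C)=C\I)[C@@H](O[Si](C)(C)C(C)(C)C)CC[C@]1(C)O[Si](C)(C)C(C)(C)C | intermediate
22 | Brown adduct: C9 alcohol (as in the target), C8 4-methoxybenzyl ether (syn), C7 vinyl | C=C[C@H](OCc1ccc(OC)cc1)[C@@H](O)[C@@H]1[C@@](C)([C@@H](OC(C)=O)CC/C(C)=C\I)[C@@H](O[Si](C)(C)C(C)(C)C)CC[C@]1(C)O[Si](C)(C)C(C)(C)C | intermediate
23 | C9 acetate of 22 | C=C[C@H](OCc1ccc(OC)cc1)[C@@H](OC(C)=O)[C@@H]1[C@@](C)([C@@H](OC(C)=O)CC/C(C)=C\I)[C@@H](O[Si](C)(C)C(C)(C)C)CC[C@]1(C)O[Si](C)(C)C(C)(C)C | intermediate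
24 | vicinal diol from the vinyl group of 23 (new carbinol centre undefined) | OCC(O)[C@H](OCc1ccc(OC)cc1)[C@@H](OC(C)=O)[C@@H]1[C@@](C)([C@@H](OC(C)=O)CC/C(C)=C\I)[C@@H](O[Si](C)(C)C(C)(C)C)CC[C@]1(C)O[Si](C)(C)C(C)(C)C | intermediate (not isolated)
25 | C7 aldehyde (C8 4-methoxybenzyl ether, C9 acetate) | O=C[C@H](OCc1ccc(OC)cc1)[C@@H](OC(C)=O)[C@@H]1[C@@](C)([C@@H](OC(C)=O)CC/C(C)=C\I)[C@@H](O[Si](C)(C)C(C)(C)C)CC[C@]1(C)O[Si](C)(C)C(C)(C)C | intermediate
26 | ten-membered carbocycle: 2,9-diacetate, 7-hydroxy, 8-(4-methoxybenzyl) ether, 11,14-bis-silyl ether, (5Z) | CC(=O)O[C@H]1CC/C(C)=C\[C@H](O)[C@H](OCc3ccc(OC)cc3)[C@@H](OC(C)=O)[C@@H]2[C@]1(C)[C@@H](O[Si](C)(C)C(C)(C)C)CC[C@]2(C)O[Si](C)(C)C(C)(C)C | intermediate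
27 | C7 2-bromopropionate of 26 (both CHBr epimers) | CC(=O)O[C@H]1CC/C(C)=C\[C@H](OC(=O)C(C)Br)[C@H](OCc3ccc(OC)cc3)[C@@H](OC(C)=O)[C@@H]2[C@]1(C)[C@@H](O[Si](C)(C)C(C)(C)C)CC[C@]2(C)O[Si](C)(C)C(C)(C)C | intermediate
28 | C8 alcohol | CC(=O)O[C@H]1CC/C(C)=C\[C@H](OC(=O)C(C)Br)[C@H](O)[C@@H](OC(C)=O)[C@@H]2[C@]1(C)[C@@H](O[Si](C)(C)C(C)(C)C)CC[C@]2(C)O[Si](C)(C)C(C)(C)C | intermediate
29 | C8 ketone | CC(=O)O[C@H]1CC/C(C)=C\[C@H](OC(=O)C(C)Br)C(=O)[C@@H](OC(C)=O)[C@@H]2[C@]1(C)[C@@H](O[Si](C)(C)C(C)(C)C)CC[C@]2(C)O[Si](C)(C)C(C)(C)C | intermediate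
30 | 11,14-bis(tert-butyldimethylsilyl) ether of the target | CC(=O)O[C@H]1CC/C(C)=C\[C@@H]2OC(=O)[C@H](C)[C@@]2(O)[C@@H](OC(C)=O)[C@@H]2[C@]1(C)[C@@H](O[Si](C)(C)C(C)(C)C)CC[C@]2(C)O[Si](C)(C)C(C)(C)C | intermediate
31 | target | CC(=O)O[C@H]1CC/C(C)=C\[C@@H]2OC(=O)[C@H](C)[C@@]2(O)[C@@H](OC(C)=O)[C@@H]2[C@]1(C)[C@@H](O)CC[C@]2(C)O | target

**Total step count:** 24.
**Longest linear sequence:** 20 steps (steps 1–6 and 11–24, from 1).

**Steps most likely to fail**

Step 19 (ring closure). The alkenylchromium species may be protonated or may add intermolecularly (oligomers) faster than it closes the strained ten-membered ring. The fallback closes ring B at C5=C6 by metathesis instead. It sets out from 25. Hydrodeiodination (Bu3SnH, Pd(PPh3)4 cat., THF) should give the isopropenyl aldehyde F1. An intermolecular Nozaki–Hiyama–Kishi vinylation (vinyl bromide, CrCl2, NiCl2 cat., DMSO) should give the Felkin allylic alcohol F2. Ring-closing metathesis of F2 (second-generation Grubbs catalyst, toluene, 80 °C, high dilution) should favour the Z ring alkene and comes back to the route at 26.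

Step 11 (aldol at C1). Simple diastereoselection at C2 may be low if open and closed transition states compete for the tetrasubstituted samarium enolate, and the hindered aldolate may revert by retro-aldol cleavage. The fallback sets C2 and C14 by hydride reductions instead of by the aldol transition state. It sets out from 17 as any mixture of C2 epimers. Dess–Martin oxidation should give the 1,3-diketone F3. The more reactive ring carbonyl is reduced under reagent control ((R)-Me-CBS oxazaborolidine, catecholborane, toluene, −40 °C) to the C14 alpha-carbinol F4. Hydroxyl-directed anti reduction of the side-chain ketone (Me4NBH(OAc)3, MeCN/AcOH, −20 °C) should give the anti diol F5. Selective acetylation of the less hindered C2 hydroxyl (Ac2O, pyridine, 0 °C) comes back to the route at 18.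

Step 23 (lactonisation). SmI2 may reduce the alpha-acyloxy ketone by single-electron transfer (loss of the C7 or C9 acyloxy group) in competition with C–Br reduction, and the enolate addition may show low facial selectivity. The fallback generates the ester enolate by hydride conjugate addition, with no single-electron reductant. It sets out from 26. Acylation with acryloyl chloride and iPr2NEt should give the acrylate F6. DDQ should give the C8 alcohol F7 and Dess–Martin oxidation the acrylate ketone F8. A reductive aldol cyclisation with [(Ph3P)CuH]6 (toluene, −40 °C), which is known to be syn-selective, should close the hydroxy lactone and comes back to the route at 30.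

**Further compounds**

F1 | step 19 | isopropenyl C7 aldehyde (25 with H in place of iodine) | O=C[C@H](OCc1ccc(OC)cc1)[C@@H](OC(C)=O)[C@@H]1[C@@](C)([C@@H](OC(C)=O)CCC(C)=C)[C@@H](O[Si](C)(C)C(C)(C)C)CC[C@]1(C)O[Si](C)(C)C(C)(C)C
F2 | step 19 | C7 allylic alcohol with C6 vinyl and C5 isopropenyl termini | C=C[C@H](O)[C@H](OCc1ccc(OC)cc1)[C@@H](OC(C)=O)[C@@H]1[C@@](C)([C@@H](OC(C)=O)CCC(C)=C)[C@@H](O[Si](C)(C)C(C)(C)C)CC[C@]1(C)O[Si](C)(C)C(C)(C)C
F3 | step 11 | C2,C14 1,3-diketone | CC(C)(C)[Si](C)(C)OC[C@@H]1[C@@](C)(C(=O)CC/C(C)=C\I)C(=O)CC[C@]1(C)O[Si](C)(C)C(C)(C)C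
F4 | step 11 | C14 alpha-carbinol with C2 ketone | CC(C)(C)[Si](C)(C)OC[C@@H]1[C@@](C)(C(=O)CC/C(C)=C\I)[C@@H](O)CC[C@]1(C)O[Si](C)(C)C(C)(C)C
F5 | step 11 | C2,C14 anti diol | CC(C)(C)[Si](C)(C)OC[C@@H]1[C@@](C)([C@@H](O)CC/C(C)=C\I)[C@@H](O)CC[C@]1(C)O[Si](C)(C)C(C)(C)C
F6 | step 23 | C7 acrylate of 26 | CC(=O)O[C@H]1CC/C(C)=C\[C@H](OC(=O)C=C)[C@H](OCc3ccc(OC)cc3)[C@@H](OC(C)=O)[C@@H]2[C@]1(C)[C@@H](O[Si](C)(C)C(C)(C)C)CC[C@]2(C)O[Si](C)(C)C(C)(C)C
F7 | step 23 | C7 acrylate C8 alcohol | CC(=O)O[C@H]1CC/C(C)=C\[C@H](OC(=O)C=C)[C@H](O)[C@@H](OC(C)=O)[C@@H]2[C@]1(C)[C@@H](O[Si](C)(C)C(C)(C)C)CC[C@]2(C)O[Si](C)(C)C(C)(C)C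
F8 | step 23 | C7 acrylate C8 ketone | CC(=O)O[C@H]1CC/C(C)=C\[C@H](OC(=O)C=C)C(=O)[C@@H](OC(C)=O)[C@@H]2[C@]1(C)[C@@H](O[Si](C)(C)C(C)(C)C)CC[C@]2(C)O[Si](C)(C)C(C)(C)C
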